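## Structural features

The target is a daucane-type sesquiterpenoid diester in which a cyclopentane (C1–C5) and a cycloheptene (C1, C5–C10) share the C1–C5 bond. C1 is the methyl-bearing quaternary fusion carbon, C2 and C3 are methylenes, C4 is the tertiary isopropyl carbinol, C5 the fusion methine, C6 the 4-hydroxybenzoyloxy carbon, C7 a methylene, C8 (methyl) and C9 the alkene carbons, and C10 the tigloyloxy carbon. The SMILES decodes to 1R,4R,5S,6R,10R: the fusion is cis (CH3-1 and H5 on the convex face), O4 lies on the cyclopentane face that carries the C5–C6 and C1–C10 bonds, O6 is on the concave face of the seven-membered ring beside C4, and O10 is on the convex face beside CH3-1. The five stereocentres form one contiguous array, C6–C5(–C4)–C1–C10, so each can be set from a neighbour. Fragile groups are the allylic, neopentylic tiglate (ionisation, acyl transfer), the free phenol, the tertiary alcohol 1,3 to the C6 oxygen (retro-aldol at the ketone stage, dehydration in acid) and the trisubstituted alkene (no hydrogenolysis). The real difficulty is the quaternary C1 wedged between C5 and C10, and the C10 oxygen on the convex face, which is the face from which an external hydride is expected to approach a C10 ketone. The key step uses the fact that C1 is β to C6 and C4 is β to C6 through C5: with C6 as a ketone, C1–CH3 is a conjugate-addition bond and C4–C5 an aldol bond of the same C5 enolate, and the aldol closes the cyclopentane.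

## Logic of the disconnections

31 ⇒ 30. The acyl–O bond of a pivalate on the phenol is cut. The phenol must be masked through enolisation, cuprate, hydride and Mitsunobu chemistry, and a pivalate has no α-hydrogen. The demand on the forward step is an aminolysis that takes the aryl pivalate and leaves the C6 benzoate and C10 tiglate.

30 ⇒ 28 + 29. The C10–O bond is cut so that the oxygen comes from acid 29 and C10 is inverted. An external hydride is expected on the convex face of the C10 ketone, which gives 10S (O10 trans to CH3-1), whereas the target is 10R; a hydride reduction followed by retentive acylation would therefore end in the 10-epimer. An invertive esterification joins inversion and acylation in one step. It demands direct displacement at a neopentylic allylic carbon without allylic transposition or elimination.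

28 ⇒ 27. The C10–H bond is cut (1,2-reduction of the enone). The step needs carbonyl over conjugate reduction and one face.

27 ⇒ 24 ⇒ 22. The C8–CH3 bond and the C8=C9 unsaturation are removed in turn. The C10 ketone is flanked by quaternary C1 and can enolise only toward C9, so both desaturations are regiospecific. The forward steps need soft enolisation that spares two aryl esters; the tertiary C4 hydroxyl rides through as a trimethylsilyl ether picked up in the same operation.

22 ⇒ 21 ⇒ 20. The C10 carbonyl goes back to the silyl-protected carbinol. This stereocentre has by then done its work, which was to control C1.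

20 ⇒ 16 + 18, and 18 ⇒ 17. The C6–O acyl bond is cut. The demand is acylation of the secondary C6 hydroxyl beside the tertiary C4 hydroxyl.

16 ⇒ 14. The C6–H bond is cut. Hydride must enter anti to C4; this requires external hydride on an O4–boron chelate, because internal delivery from O4 would give the 6-epimer.

14 ⇒ 12. The key disconnection cuts C1–CH3 and C4–C5. One ring, two skeletal bonds and three stereocentres are removed, leaving a monocyclic enone with one stereocentre. The forward step needs anti addition relative to the C10 silyloxy group and ring closure before any enolate equilibration.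

12 ⇒ 11 ⇒ 4 + 8. The ketone is unmasked from a dioxolane, and the C1–C2 bond is cut (conjugate addition, then re-oxidation to the enone). The isopropyl ketone is carried inside the nucleophile as a ketal, because adding an isopropyl organometallic to a side-chain aldehyde with the enone present would not be chemoselective.

4 ⇒ 3 ⇒ 2 ⇒ 1. The single stereocentre that steers everything comes from desymmetrising a meso endoperoxide; the step needs high enantioselectivity from a chiral base.

8 ⇒ 7 ⇒ 6 ⇒ 5. The side-chain bromide is traced to a β-keto ester by functional-group changes only.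

## Other disconnections considered

Alternative 1: The cut is C6–C7. In the forward sense Me2AlCl activates the aldehyde of the cyclopentane carbaldehyde A2; C7 of the 1,1-disubstituted alkene attacks C6 while a C9 hydrogen passes to oxygen, giving hydroazulene A1.
- In its favour: the ring closes late, the C8=C9 alkene with its methyl appears in place, and A1 already holds the C10 tiglate with C6–OH free. Only aroylation and two deprotections would remain. On endgame length, and in needing no redox work at C8–C10, it is better than the chosen plan.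
- Against it: A2 must already contain C1, C4, C5 and C10, including the quaternary C1 with a stereogenic acyloxy side chain and an epimerisable, elimination-prone aldehyde at C5. Seven-membered ene closures are entropically slow, the allylic tiglate is exposed to a Lewis acid, hydrogen transfer from the methyl would give an exocyclic alkene, and the C6 configuration depends on the transition-state shape.
- Comparison: structurally the chosen plan creates C1, C4 and C5 in its key step, while alternative 1 moves that problem into the synthesis of A2. Mechanistically a concerted pericyclic closure stands against an anionic cascade, each with one uncertain selectivity. In overall step count the two are expected to be about equal.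

Alternative 2: The cuts are C1–C5 and C7–C8. Et3N in trifluoroethanol would turn the dienyl chloromethyl ketone A4 into an oxyallyl cation that adds across the tethered diene, giving the cis-hydroazulenone A3.
- In its favour: both rings and two bonds form from an acyclic precursor with one stereocentre, and the C8 methyl is included. In A3 the C8 hydrogen lies on the convex face, so an ene-type photooxygenation could place oxygen on C10 from that face while moving the alkene to C8=C9. On the C10 configuration and on step economy it is better than the chosen plan.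
- Against it: the oxyallyl cation comes from an unsubstituted chloromethyl ketone with no stabilising group, its terminus is next to the fully substituted C4, and the diene terminus C1 is disubstituted. Ring-fusion geometry, C4 relative to C1/C5, and the C8 methyl all depend on one remote centre. Favorskii and solvolysis pathways compete.
- Comparison: the chosen plan has clearer control of C1, C4 and C5 (anti addition, tether, metal chelate). Alternative 2 is shorter and better placed at C10 but weaker in predictability of its key step.

Alternative 3: The cut is C1–C5, made by a 1,2-shift. KOtBu would deprotonate the tertiary alcohol of the decalin hydroxy mesylate A6, and C1 would migrate from C6 to C5 as mesylate leaves, giving hydroazulenone A5.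
- In its favour: the absolute configuration comes from (R)-Wieland–Miescher ketone A7, which is equal or better than a desymmetrisation. Quaternary C1 exists from the start (better), the shift is stereospecific, and C10 is already at the ketone level as a ketal, saving the desilylation and oxidation of the chosen plan (better there).
- Against it: A5 lacks the isopropyl carbinol. C4 would have to be oxidised to a ketone that is 1,3 to the C6 ketone, and an isopropyl nucleophile added to that enolisable β-diketone with facial control. C5 is epimerisable, and the C8 methyl, C8=C9 and C10 problems remain as in the chosen plan.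
- Comparison: both plans give a cis-hydroazulen-6-one. The chosen plan builds the C4 carbinol in the ring-forming step, whereas alternative 3 must add it afterwards and is expected to be longer.

Key step: step 9

Remarks on the chemistry (assumptions):
- Bicyclic compounds are named with the daucane locants C1–C10 defined above; "14-nor" means the C8 methyl is still absent.
- In step 2 the quinidine-derived base is assumed to give the S alcohol; with the opposite sense of induction the quinine-derived pseudoenantiomer is used.
- The C8 configuration drawn for 25 is inconsequential, since C8 becomes trigonal again in the same step.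

## Route

Step 1
Reactants: 1 cyclohepta-1,3-diene
Product: 2 (1R,5S)-6,7-dioxabicyclo[3.2.2]non-8-ene
Conditions: O2, hν (visible), tetraphenylporphyrin (cat.), CH2Cl2, 0 °C
Reagents that add atoms: dioxygen O=O
Why: Sensitised photooxygenation; singlet oxygen adds to the cisoid diene in a [4+2] cycloaddition and gives the meso endoperoxide.

Step 2
Reactants: 2 (1R,5S)-6,7-dioxabicyclo[3.2.2]non-8-ene
Product: 3 (S)-4-hydroxycyclohept-2-en-1-one
Conditions: O-acetylcupreidine (10 mol %), CH2Cl2, rt
Reagents that add atoms: none
Why: Kornblum–DeLaMare rearrangement run as a desymmetrisation; the chiral bifunctional base removes one of the two enantiotopic bridgehead hydrogens, the O–O bond breaks, and the remaining carbinol carbon becomes the S stereocentre.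

Step 3
Reactants: 3 (S)-4-hydroxycyclohept-2-en-1-one
Product: 4 (S)-4-[(tert-butyldimethylsilyl)oxy]cyclohept-2-en-1-one
Conditions: TBSCl, imidazole, DMF, 0 °C → rt
Reagents that add atoms: tert-butyldimethylsilyl chloride CC(C)(C)[Si](C)(C)Cl
Why: Standard silylation of a secondary alcohol; the bulky silyl ether later shields one face of the enone.

Step 4
Reactants: 5 ethyl 4-methyl-3-oxopentanoate
Product: 6 ethyl 2-(2-isopropyl-1,3-dioxolan-2-yl)acetate
Conditions: HOCH2CH2OH, TsOH·H2O (cat.), toluene, reflux, Dean–Stark
Reagents that add atoms: ethylene glycol OCCO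
Why: Acid-catalysed ketalisation of the ketone of a β-keto ester with removal of water; the ester does not react.

Step 5
Reactants: 6 ethyl 2-(2-isopropyl-1,3-dioxolan-2-yl)acetate
Product: 7 2-(2-isopropyl-1,3-dioxolan-2-yl)ethan-1-ol
Conditions: LiAlH4, THF, 0 °C
Reagents that add atoms: none
Why: Hydride reduction of the ester to the primary alcohol; the ketal is inert to hydride and to the basic work-up.

Step 6
Reactants: 7 2-(2-isopropyl-1,3-dioxolan-2-yl)ethan-1-ol
Product: 8 2-(2-bromoethyl)-2-isopropyl-1,3-dioxolane
Conditions: CBr4, PPh3, CH2Cl2, 0 °C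
Reagents that add atoms: carbon tetrabromide BrC(Br)(Br)Br
Why: Appel bromination of a primary alcohol under neutral conditions that leave the ketal intact.

Step 7
Reactants: 8 2-(2-bromoethyl)-2-isopropyl-1,3-dioxolane; 4 (S)-4-[(tert-butyldimethylsilyl)oxy]cyclohept-2-en-1-one
Product: 11 (S)-4-[(tert-butyldimethylsilyl)oxy]-3-[2-(2-isopropyl-1,3-dioxolan-2-yl)ethyl]cyclohept-2-en-1-one, via Grignard reagent 9 (not isolated), via trimethylsilyl enol ether 10 (not isolated)
Conditions: 8, Mg, THF, 25 °C; then CuBr·SMe2 (10 mol %), TMSCl, 4, THF, −78 °C; then Pd(OAc)2 (10 mol %), O2 (1 atm), DMSO, 40 °C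
Reagents that add atoms: none
Why: Copper-catalysed conjugate addition of the Grignard reagent with silyl trapping, then Saegusa oxidation: the palladium enolate of divalent palladium loses the C3 hydrogen, and the zerovalent palladium formed is reoxidised by O2. The addition goes anti to the silyloxy group, but that centre is erased when the enone is restored, so only the original S centre remains.

Step 8
Reactants: 11 (S)-4-[(tert-butyldimethylsilyl)oxy]-3-[2-(2-isopropyl-1,3-dioxolan-2-yl)ethyl]cyclohept-2-en-1-one
Product: 12 (S)-4-[(tert-butyldimethylsilyl)oxy]-3-(4-methyl-3-oxopentyl)cyclohept-2-en-1-one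
Conditions: PPTS, acetone–H2O, 60 °C
Reagents that add atoms: water O
Why: Mild acid-catalysed ketal hydrolysis; a secondary TBS ether survives pyridinium tosylate in aqueous acetone.

Step 9
Reactants: 12 (S)-4-[(tert-butyldimethylsilyl)oxy]-3-(4-methyl-3-oxopentyl)cyclohept-2-en-1-one
Product: 14 (1R,4R,5R,10S)-10-[(tert-butyldimethylsilyl)oxy]-4-hydroxy-14-nordaucan-6-one, via lithium enolate 13 (not isolated)
Conditions: Me2CuLi (from CuI and MeLi), Et2O, −78 → −20 °C; then aq. NH4Cl, −20 °C
Reagents that add atoms: lithium dimethylcuprate [Li+].C[Cu-]C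
Why: Tandem conjugate addition–intramolecular aldol (Michael–aldol cascade) with a Gilman cuprate. The cuprate forms a π-complex with the enone, adds at C1 to a β-cuprio enolate of trivalent copper and reductively eliminates to form C1–CH3, leaving lithium enolate 13 with its double bond fixed between C5 and C6. C5 of this enolate then attacks the tethered isopropyl ketone in a 5-(enolexo)-exo-trig aldol, which forms C4–C5 and closes the cyclopentane. At C1 the methyl enters anti to the C10 silyloxy group (substrate control by the γ-stereocentre), giving 1R. At C5 the three-atom tether C2–C3–C4 can reach only the face on which C2 stands, so the fusion is cis. At C4 lithium bridges the enolate and ketone oxygens in a closed transition state, placing O4 on the side of C6 and the isopropyl group outside, giving 4R. The step needs 1,4- over 1,2-addition (soft cuprate, hindered saturated ketone), a regiodefined C5 enolate (no base is present, so the C7 enolate never forms) and no retro-aldol or dehydration (cold buffered quench).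

Step 10
Reactants: 14 (1R,4R,5R,10S)-10-[(tert-butyldimethylsilyl)oxy]-4-hydroxy-14-nordaucan-6-one
Product: 16 (1R,4R,5S,6R,10S)-10-[(tert-butyldimethylsilyl)oxy]-14-nordaucane-4,6-diol, via diethylboron chelate 15 (not isolated)
Conditions: Et2BOMe, THF–MeOH (4:1), rt → −78 °C; NaBH4, −78 °C; then AcOH, MeOH co-evaporation
Reagents that add atoms: none
Why: Narasaka–Prasad reduction; boron on O4 chelates the C6 carbonyl on the concave face and external hydride attacks the convex face, anti to C4, giving 6R with O6 syn to O4. Internal hydride delivery from O4 would give the 6-epimer, so a chelate with external hydride is used.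

Step 11
Reactants: 17 4-hydroxybenzoic acid
Product: 18 4-(pivaloyloxy)benzoic acid
Conditions: PivCl, aq. NaOH, THF, 0 °C; then HCl
Reagents that add atoms: pivaloyl chloride CC(C)(C)C(Cl)=O
Why: Schotten–Baumann acylation of the phenoxide; any mixed anhydride at the carboxylate hydrolyses on work-up.

Step 12
Reactants: 18 4-(pivaloyloxy)benzoic acid; 16 (1R,4R,5S,6R,10S)-10-[(tert-butyldimethylsilyl)oxy]-14-nordaucane-4,6-diol
Product: 20 (1R,4R,5S,6R,10S)-10-[(tert-butyldimethylsilyl)oxy]-4-hydroxy-14-nordaucan-6-yl 4-(pivaloyloxy)benzoate, via acid chloride 19 (not isolated)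
Conditions: 18, (COCl)2, DMF (cat.), CH2Cl2, 0 °C → rt; then 16, Et3N, DMAP, CH2Cl2, 0 °C → rt
Reagents that add atoms: none
Why: DMAP-catalysed acylation with an acid chloride; the secondary C6 hydroxyl reacts and the tertiary C4 hydroxyl does not.

Step 13
Reactants: 20 (1R,4R,5S,6R,10S)-10-[(tert-butyldimethylsilyl)oxy]-4-hydroxy-14-nordaucan-6-yl 4-(pivaloyloxy)benzoate
Product: 21 (1R,4R,5S,6R,10S)-4,10-dihydroxy-14-nordaucan-6-yl 4-(pivaloyloxy)benzoate
Conditions: HF·pyridine, pyridine, THF, 0 °C → rt
Reagents that add atoms: none
Why: Fluoride-mediated desilylation under weakly acidic, non-nucleophilic conditions, which spare both aryl esters and avoid acyl migration.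

Step 14
Reactants: 21 (1R,4R,5S,6R,10S)-4,10-dihydroxy-14-nordaucan-6-yl 4-(pivaloyloxy)benzoate
Product: 22 (1R,4R,5S,6R)-4-hydroxy-10-oxo-14-nordaucan-6-yl 4-(pivaloyloxy)benzoate
Conditions: Dess–Martin periodinane, CH2Cl2, rt
Reagents that add atoms: none
Why: Dess–Martin oxidation of the only secondary alcohol; the tertiary C4 hydroxyl cannot be oxidised.

Step 15
Reactants: 22 (1R,4R,5S,6R)-4-hydroxy-10-oxo-14-nordaucan-6-yl 4-(pivaloyloxy)benzoate
Product: 24 (1R,4R,5S,6R)-10-oxo-4-[(trimethylsilyl)oxy]-14-nordauc-8-en-6-yl 4-(pivaloyloxy)benzoate, via bis(trimethylsilyl) compound 23 (not isolated)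
Conditions: TMSOTf, Et3N, CH2Cl2, 0 °C; then Pd(OAc)2 (1.1 equiv), MeCN, rt
Reagents that add atoms: trimethylsilyl trifluoromethanesulfonate C[Si](C)(C)OS(=O)(=O)C(F)(F)F
Why: Soft enolisation followed by Saegusa oxidation; the ketone can enolise only toward C9 because C1 is quaternary, so the C8=C9 enone forms regiospecifically. The tertiary hydroxyl is silylated in the same operation and stays masked for the next step.

Step 16
Reactants: 24 (1R,4R,5S,6R)-10-oxo-4-[(trimethylsilyl)oxy]-14-nordauc-8-en-6-yl 4-(pivaloyloxy)benzoate
Product: 27 (1R,4R,5S,6R)-4-hydroxy-10-oxodauc-8-en-6-yl 4-(pivaloyloxy)benzoate, via trimethylsilyl enol ether 25 (not isolated), via silylated enone 26 (not isolated)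
Conditions: Me2CuLi (from CuI and MeLi), TMSCl, THF, −78 °C; then Pd(OAc)2 (1.1 equiv), MeCN, rt; then 1 M HCl, THF, 0 °C
Reagents that add atoms: lithium dimethylcuprate [Li+].C[Cu-]C
Why: Silyl-accelerated cuprate conjugate addition places the methyl on C8, and a second Saegusa oxidation of the regiodefined silyl enol ether restores C8=C9 and erases the transient C8 centre. The aryl esters do not react with the cuprate at −78 °C, and the brief acid wash removes the tertiary trimethylsilyl ether.

Step 17
Reactants: 27 (1R,4R,5S,6R)-4-hydroxy-10-oxodauc-8-en-6-yl 4-(pivaloyloxy)benzoate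
Product: 28 (1R,4R,5S,6R,10S)-4,10-dihydroxydauc-8-en-6-yl 4-(pivaloyloxy)benzoate
Conditions: NaBH4, CeCl3·7H2O, MeOH, −78 °C
Reagents that add atoms: none
Why: Luche 1,2-reduction of the enone. Hydride is expected on the convex face (that of CH3-1 and H5), because the concave face is screened by C2 and C4 of the cyclopentane in either ring conformer; this gives 10S with O10 trans to CH3-1, and the next step inverts it.

Step 18
Reactants: 28 (1R,4R,5S,6R,10S)-4,10-dihydroxydauc-8-en-6-yl 4-(pivaloyloxy)benzoate; 29 tiglic acid
Product: 30 (1R,4R,5S,6R,10R)-4-hydroxy-10-{[(E)-2-methylbut-2-enoyl]oxy}dauc-8-en-6-yl 4-(pivaloyloxy)benzoate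
Conditions: 29, PPh3, DIAD, toluene, 0 °C → rt
Reagents that add atoms: none
Why: Mitsunobu esterification; the carboxylate displaces the oxyphosphonium group from the convex face with inversion, turning 10S into the required 10R. The tertiary alcohol is inert and the masked phenol cannot compete as a nucleophile.

Step 19
Reactants: 30 (1R,4R,5S,6R,10R)-4-hydroxy-10-{[(E)-2-methylbut-2-enoyl]oxy}dauc-8-en-6-yl 4-(pivaloyloxy)benzoate
Product: 31 (1R,4R,5S,6R,10R)-4-hydroxy-10-{[(E)-2-methylbut-2-enoyl]oxy}dauc-8-en-6-yl 4-hydroxybenzoate
Conditions: pyrrolidine, CH2Cl2, 0 °C → rt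
Reagents that add atoms: none
Why: Chemoselective aminolysis; the aryl pivalate has a phenoxide leaving group and is cleaved, while the hindered secondary alkyl benzoate and the conjugated tiglate are much less electrophilic and stay.

## Compound list

1 | cyclohepta-1,3-diene | C1=CC=CCCC1 | starting material
2 | (1R,5S)-6,7-dioxabicyclo[3.2.2]non-8-ene (meso) | C1=C[C@H]2CCC[C@@H]1OO2 | intermediate
3 | (S)-4-hydroxycyclohept-2-en-1-one | O=C1C=C[C@@H](O)CCC1 | intermediate
4 | (S)-4-[(tert-butyldimethylsilyl)oxy]cyclohept-2-en-1-one | O=C1C=C[C@@H](O[Si](C)(C)C(C)(C)C)CCC1 | intermediate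
5 | ethyl 4-methyl-3-oxopentanoate | CCOC(=O)CC(=O)C(C)C | starting material
6 | ethyl 2-(2-isopropyl-1,3-dioxolan-2-yl)acetate | CCOC(=O)CC1(C(C)C)OCCO1 | intermediate
7 | 2-(2-isopropyl-1,3-dioxolan-2-yl)ethan-1-ol | OCCC1(C(C)C)OCCO1 | intermediate
8 | 2-(2-bromoethyl)-2-isopropyl-1,3-dioxolane | BrCCC1(C(C)C)OCCO1 | intermediate
9 | [2-(2-isopropyl-1,3-dioxolan-2-yl)ethyl]magnesium bromide (not isolated) | Br[Mg]CCC1(C(C)C)OCCO1 | intermediate
10 | tert-butyldimethylsilyl ether of (1S,2S)-2-[2-(2-isopropyl-1,3-dioxolan-2-yl)ethyl]-4-[(trimethylsilyl)oxy]cyclohept-3-en-1-ol (not isolated) | C[Si](C)(C)OC1=C[C@H](CCC2(C(C)C)OCCO2)[C@@H](O[Si](C)(C)C(C)(C)C)CCC1 | intermediate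
11 | (S)-4-[(tert-butyldimethylsilyl)oxy]-3-[2-(2-isopropyl-1,3-dioxolan-2-yl)ethyl]cyclohept-2-en-1-one | CC(C)C1(OCCO1)CCC2=CC(=O)CCC[C@@H]2O[Si](C)(C)C(C)(C)C | intermediate
12 | (S)-4-[(tert-butyldimethylsilyl)oxy]-3-(4-methyl-3-oxopentyl)cyclohept-2-en-1-one (key-step precursor) | CC(C)C(=O)CCC1=CC(=O)CCC[C@@H]1O[Si](C)(C)C(C)(C)C | intermediate
13 | lithium C1(2)-enolate of (3R,4S)-4-[(tert-butyldimethylsilyl)oxy]-3-methyl-3-(4-methyl-3-oxopentyl)cycloheptan-1-one (not isolated) | [Li+].CC(C)(C)[Si](C)(C)O[C@H]1CCCC([O-])=C[C@@]1(C)CCC(=O)C(C)C | intermediate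
14 | (1R,4R,5R,10S)-10-[(tert-butyldimethylsilyl)oxy]-4-hydroxy-14-nordaucan-6-one, cis-fused (key-step product) | CC(C)(C)[Si](C)(C)O[C@H]1CCCC(=O)[C@@H]2[C@@]1(C)CC[C@@]2(O)C(C)C | intermediate
15 | 4-O-diethylboryl derivative of 14, boron chelated by the C6 carbonyl (not isolated) | CC(C)(C)[Si](C)(C)O[C@H]1CCCC(=O)[C@@H]2[C@@]1(C)CC[C@@]2(OB(CC)CC)C(C)C | intermediate
16 | (1R,4R,5S,6R,10S)-10-[(tert-butyldimethylsilyl)oxy]-14-nordaucane-4,6-diol | CC(C)(C)[Si](C)(C)O[C@H]1CCC[C@@H](O)[C@@H]2[C@@]1(C)CC[C@@]2(O)C(C)C | intermediate
17 | 4-hydroxybenzoic acid | OC(=O)c1ccc(O)cc1 | starting material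
18 | 4-(pivaloyloxy)benzoic acid | CC(C)(C)C(=O)Oc1ccc(cc1)C(=O)O | intermediate
19 | 4-(pivaloyloxy)benzoyl chloride (not isolated) | CC(C)(C)C(=O)Oc1ccc(cc1)C(Cl)=O | intermediate
20 | (1R,4R,5S,6R,10S)-10-[(tert-butyldimethylsilyl)oxy]-4-hydroxy-14-nordaucan-6-yl 4-(pivaloyloxy)benzoate | CC(C)(C)[Si](C)(C)O[C@H]1CCC[C@@H](OC(=O)c3ccc(OC(=O)C(C)(C)C)cc3)[C@@H]2[C@@]1(C)CC[C@@]2(O)C(C)C | intermediate
21 | (1R,4R,5S,6R,10S)-4,10-dihydroxy-14-nordaucan-6-yl 4-(pivaloyloxy)benzoate | O[C@H]1CCC[C@@H](OC(=O)c3ccc(OC(=O)C(C)(C)C)cc3)[C@@H]2[C@@]1(C)CC[C@@]2(O)C(C)C | intermediate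
22 | (1R,4R,5S,6R)-4-hydroxy-10-oxo-14-nordaucan-6-yl 4-(pivaloyloxy)benzoate | O=C1CCC[C@@H](OC(=O)c3ccc(OC(=O)C(C)(C)C)cc3)[C@@H]2[C@@]1(C)CC[C@@]2(O)C(C)C | intermediate
23 | (1R,4R,5S,6R)-4,10-bis[(trimethylsilyl)oxy]-14-nordauc-9-en-6-yl 4-(pivaloyloxy)benzoate (not isolated) | C[Si](C)(C)OC1=CCC[C@@H](OC(=O)c3ccc(OC(=O)C(C)(C)C)cc3)[C@@H]2[C@@]1(C)CC[C@@]2(O[Si](C)(C)C)C(C)C | intermediate
24 | (1R,4R,5S,6R)-10-oxo-4-[(trimethylsilyl)oxy]-14-nordauc-8-en-6-yl 4-(pivaloyloxy)benzoate | O=C1C=CC[C@@H](OC(=O)c3ccc(OC(=O)C(C)(C)C)cc3)[C@@H]2[C@@]1(C)CC[C@@]2(O[Si](C)(C)C)C(C)C | intermediate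
25 | (1R,4R,5S,6R,8R)-4,10-bis[(trimethylsilyl)oxy]dauc-9-en-6-yl 4-(pivaloyloxy)benzoate (not isolated) | C[Si](C)(C)OC1=C[C@H](C)C[C@@H](OC(=O)c3ccc(OC(=O)C(C)(C)C)cc3)[C@@H]2[C@@]1(C)CC[C@@]2(O[Si](C)(C)C)C(C)C | intermediate
26 | (1R,4R,5S,6R)-10-oxo-4-[(trimethylsilyl)oxy]dauc-8-en-6-yl 4-(pivaloyloxy)benzoate (not isolated) | O=C1C=C(C)C[C@@H](OC(=O)c3ccc(OC(=O)C(C)(C)C)cc3)[C@@H]2[C@@]1(C)CC[C@@]2(O[Si](C)(C)C)C(C)C | intermediate
27 | (1R,4R,5S,6R)-4-hydroxy-10-oxodauc-8-en-6-yl 4-(pivaloyloxy)benzoate | O=C1C=C(C)C[C@@H](OC(=O)c3ccc(OC(=O)C(C)(C)C)cc3)[C@@H]2[C@@]1(C)CC[C@@]2(O)C(C)C | intermediate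
28 | (1R,4R,5S,6R,10S)-4,10-dihydroxydauc-8-en-6-yl 4-(pivaloyloxy)benzoate | O[C@H]1C=C(C)C[C@@H](OC(=O)c3ccc(OC(=O)C(C)(C)C)cc3)[C@@H]2[C@@]1(C)CC[C@@]2(O)C(C)C | intermediate
29 | tiglic acid, (E)-2-methylbut-2-enoic acid | C/C=C(\C)C(=O)O | starting material
30 | (1R,4R,5S,6R,10R)-4-hydroxy-10-{[(E)-2-methylbut-2-enoyl]oxy}dauc-8-en-6-yl 4-(pivaloyloxy)benzoate | C/C=C(\C)C(=O)O[C@@H]1C=C(C)C[C@@H](OC(=O)c3ccc(OC(=O)C(C)(C)C)cc3)[C@@H]2[C@@]1(C)CC[C@@]2(O)C(C)C | intermediate
31 | (1R,4R,5S,6R,10R)-4-hydroxy-10-{[(E)-2-methylbut-2-enoyl]oxy}dauc-8-en-6-yl 4-hydroxybenzoate (CNP0273650.8) | C/C=C(\C)C(=O)O[C@@H]1C=C(C)C[C@@H](OC(=O)c3ccc(O)cc3)[C@@H]2[C@@]1(C)CC[C@@]2(O)C(C)C | target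

## Step count and least certain steps

Total: 19 steps. Longest linear sequence: 15 steps (1–3, 7–10, 12–19).

**Step 9 (key step).** The most likely failure is slow conjugate addition at the fully substituted β-carbon next to the silyloxy carbon, which would let 1,2-addition to the side-chain ketone or reductive loss of the γ-silyloxy group compete. Next most likely is incomplete ring closure or retro-aldol on warming. The fallback splits the cascade and sets out from 12. Me2CuLi with TMSCl in THF at −78 °C (silyl-accelerated addition) should give the trimethylsilyl enol ether of the 1-methyl adduct F1. An intramolecular Mukaiyama aldol of F1 (TiCl4, CH2Cl2, −78 °C), again through a metal-bridged arrangement of the two oxygens, should close the cyclopentane and return to the route at 14.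

**Step 18.** Displacement at the neopentylic allylic C10 may be slow, so that elimination to a diene or capture at C8 through an ionised allyl system takes over. The fallback avoids substitution at C10 and sets out from 27. A hydroxyl-directed reduction with Me4NBH(OAc)3 (MeCN–AcOH, −20 °C → rt) should bind boron to O4, which is cis-1,3 to C10 on the cyclopentane, and hand hydride to the concave face, giving the (10R)-alcohol F2. Retentive Yamaguchi acylation (29, 2,4,6-trichlorobenzoyl chloride, Et3N, THF; then DMAP, toluene, 60 °C) through tiglic 2,4,6-trichlorobenzoic anhydride F3 returns to the route at 30.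

**Step 17.** Facial selectivity may be poor, with hydride delivered partly to the concave face, giving a mixture of C10 epimers. The fallback replaces substrate control by reagent control and sets out from 27: CBS reduction with the 2-methyl-oxazaborolidine enantiomer matched to convex-face delivery and catecholborane (toluene, −78 °C), returning at 28. Any 10R epimer formed is the alcohol F2 above and can be carried to 30 by the retentive acylation, so the two esterification modes are stereocomplementary.

**Step 2.** Enantioselection may be eroded by a competing non-selective base pathway, or the sense of induction may be opposite to that assumed. The fallback replaces chiral-base desymmetrisation by enzymatic desymmetrisation and sets out from 1: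
- Pd(OAc)2-catalysed cis-1,4-diacetoxylation (LiOAc, LiCl, benzoquinone, AcOH) gives meso cis-cyclohept-2-ene-1,4-diyl diacetate F4.
- Lipase hydrolysis of one enantiotopic acetate gives (1R,4S)-4-hydroxycyclohept-2-en-1-yl acetate F5.
- TBSCl/imidazole gives the silyl ether acetate F6.
- K2CO3/MeOH gives (1R,4S)-4-[(tert-butyldimethylsilyl)oxy]cyclohept-2-en-1-ol F7.
- MnO2 oxidation returns to the route at 4.

If the lipase frees the other acetate, the complementary lipase acetylation of the meso diol gives the needed monoacetate.

## Further compounds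

F1 | step 9 | tert-butyldimethylsilyl ether of (1S,2R)-2-methyl-2-(4-methyl-3-oxopentyl)-4-[(trimethylsilyl)oxy]cyclohept-3-en-1-ol | CC(C)(C)[Si](C)(C)O[C@H]1CCCC(O[Si](C)(C)C)=C[C@@]1(C)CCC(=O)C(C)C
F2 | step 18 | (1R,4R,5S,6R,10R)-4,10-dihydroxydauc-8-en-6-yl 4-(pivaloyloxy)benzoate | O[C@@H]1C=C(C)C[C@@H](OC(=O)c3ccc(OC(=O)C(C)(C)C)cc3)[C@@H]2[C@@]1(C)CC[C@@]2(O)C(C)C
F3 | step 18 | (E)-2-methylbut-2-enoic 2,4,6-trichlorobenzoic anhydride | C/C=C(\C)C(=O)OC(=O)c1c(Cl)cc(Cl)cc1Cl
F0 | step 17 | none | none
F4 | step 2 | meso cis-cyclohept-2-ene-1,4-diyl diacetate | CC(=O)O[C@H]1C=C[C@@H](OC(C)=O)CCC1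
F5 | step 2 | (1R,4S)-4-hydroxycyclohept-2-en-1-yl acetate | CC(=O)O[C@H]1C=C[C@@H](O)CCC1
F6 | step 2 | (1R,4S)-4-[(tert-butyldimethylsilyl)oxy]cyclohept-2-en-1-yl acetate | CC(=O)O[C@H]1C=C[C@@H](O[Si](C)(C)C(C)(C)C)CCC1
F7 | step 2 | (1R,4S)-4-[(tert-butyldimethylsilyl)oxy]cyclohept-2-en-1-ol | O[C@H]1C=C[C@@H](O[Si](C)(C)C(C)(C)C)CCC1
A1 | alternative 1 | (1R,4R,5S,6R,10R)-6-hydroxy-4-[(triethylsilyl)oxy]dauc-8-en-10-yl (E)-2-methylbut-2-enoate | C/C=C(\C)C(=O)O[C@@H]1C=C(C)C[C@@H](O)[C@@H]2[C@@]1(C)CC[C@@]2(O[Si](CC)(CC)CC)C(C)C
A2 | alternative 1 | cyclopentanecarbaldehyde bearing the C1 methyl, the C4 isopropyl triethylsilyl ether and the C10 tigloyloxy 3-methylbut-3-enyl side chain | C/C=C(\C)C(=O)O[C@H](CC(C)=C)[C@]1(C)CC[C@@](O[Si](CC)(CC)CC)(C(C)C)[C@@H]1C=O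
A3 | alternative 2 | cis-fused 4-[(triethylsilyl)oxy]dauc-9-en-6-one with the C8 methyl stereocentre | C1=C[C@@H](C)CC(=O)[C@@H]2[C@@]1(C)CC[C@@]2(O[Si](CC)(CC)CC)C(C)C
A4 | alternative 2 | (S,7E,9E)-1-chloro-4-isopropyl-7-methyl-4-[(triethylsilyl)oxy]undeca-7,9-dien-2-one | ClCC(=O)C[C@](O[Si](CC)(CC)CC)(C(C)C)CC/C(C)=C/C=C/C
A5 | alternative 3 | cis-fused hydroazulen-6-one with C10 dioxolane and C4 tert-butyldimethylsilyl ether | C12(OCCO1)CCCC(=O)[C@@H]3[C@@]2(C)CC[C@H]3O[Si](C)(C)C(C)(C)C
A6 | alternative 3 | trans-decalin with C6 tertiary hydroxyl, C5 mesylate, C4 tert-butyldimethylsilyl ether, C1 methyl and C10 dioxolane | C[C@@]12CC[C@@H](O[Si](C)(C)C(C)(C)C)[C@H](OS(C)(=O)=O)[C@@]1(O)CCCC23OCCO3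
A7 | alternative 3 | (R)-Wieland–Miescher ketone | C[C@@]12CCC(=O)C=C1CCCC2=O
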